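**Retrosynthetic overview**

1. Feature: ring D1 (O1, C2, C3, C3a, C7a; its arene carries the styryl arm at C5) and ring D2 (O1', C2', C3', C3a', C7a'; fused to the central resorcinol arene, whose C4' is bonded to C3) each have an ether-type sp3 carbon, C2 and C2', bearing the same 4-hydroxyphenyl group trans to the aryl on C3 or C3'.
2. Both C2–aryl and C2'–aryl bonds are therefore cut at once to a bis(2,3-dihydrobenzofuran-2-carboxylic acid) and 4-bromoanisole (twofold decarboxylative arylation; the acid configuration need not be controlled). The styryl arm follows by a Heck reaction at the C5 chloride, and the seven methyl ethers are cleaved last.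
3. Rings D1 and D2 are closed together, late, by twofold α-bromination and base-induced ring contraction of a bis(dihydrocoumarin).
4. C3' and C3 come from two Rh-catalysed asymmetric conjugate arylations: 3,5-dimethoxyphenylboronic acid onto 5-bromo-7-methoxycoumarin (sets C3'), then the boronic acid made from that bromide onto 6-chlorocoumarin (sets C3 and forms C3–C4').
5. Ring order: coumarin lactone on the central arene (from 2-bromo-4,6-dimethoxybenzaldehyde, which fixes the Br/OMe pattern without a regioselective phenol alkylation), second lactone brought in as 6-chlorocoumarin, then D1 and D2 by contraction.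

Key step: step 8

Assumption: the facial sense of (S)-Segphos on both coumarins is taken as the mirror image of the (R)-ligand to (R)-4-arylchroman-2-one correlation of simple coumarins; if a model addition shows otherwise, (R)-Segphos is used in steps 3 and 5.

**Step 1**
Reactants: 1 2-bromo-4,6-dimethoxybenzaldehyde
Product: 2 2-bromo-6-hydroxy-4-methoxybenzaldehyde
Conditions: BCl3 (1.2 equiv), CH2Cl2, −78 to 0 °C; aqueous work-up
Reagents that add atoms: none
Why: BCl3 chelates between the aldehyde oxygen and the ortho methoxy group, so only the C6 methyl ether is cleaved (chelation-directed ortho-demethylation) and the C4 ether and the bromide are left alone.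

**Step 2**
Reactants: 2 2-bromo-6-hydroxy-4-methoxybenzaldehyde; 3 ethyl (triphenylphosphoranylidene)acetate
Product: 5 5-bromo-7-methoxycoumarin, via ethyl (E)-3-(2-bromo-6-hydroxy-4-methoxyphenyl)acrylate 4 (not isolated)
Conditions: N,N-diethylaniline, reflux
Reagents that add atoms: none
Why: Wittig olefination with the stabilised ylide gives the (E)-cinnamate 4, which at the reflux temperature of the solvent isomerises about the double bond and lactonises with loss of ethanol, the standard coumarin synthesis from salicylaldehydes.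

**Step 3**
Reactants: 5 5-bromo-7-methoxycoumarin; 6 3,5-dimethoxyphenylboronic acid
Product: 7 (4S)-5-bromo-4-(3,5-dimethoxyphenyl)-7-methoxychroman-2-one
Conditions: 6 (4 equiv), Rh(acac)(C2H4)2 (3 mol%), (S)-Segphos (3.3 mol%), dioxane/H2O 10:1, 60 °C
Reagents that add atoms: none
Why: Hayashi–Miyaura asymmetric 1,4-addition, in which the aryl group on monovalent rhodium bound to (S)-Segphos inserts across one enantioface of the coumarin C3=C4 bond and sets C4 as S (the later C3'), while the aryl bromide is inert to rhodium under these neutral conditions.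

**Step 4**
Reactants: 7 (4S)-5-bromo-4-(3,5-dimethoxyphenyl)-7-methoxychroman-2-one
Product: 9 [(4S)-4-(3,5-dimethoxyphenyl)-7-methoxy-2-oxochroman-5-yl]boronic acid, via pinacol boronate 8 (not isolated)
Conditions: B2pin2 (1.3 equiv), Pd(dppf)Cl2 (5 mol%), KOAc (3 equiv), dioxane, 90 °C; then NaIO4, 1 M HCl, THF/H2O, rt
Reagents that add atoms: bis(pinacolato)diboron, CC1(C)OB(OC1(C)C)B1OC(C)(C)C(C)(C)O1; water, O
Why: Miyaura borylation of the aryl bromide by zerovalent palladium with the weak base KOAc leaves the lactone untouched, and periodate cleavage of pinacol in the acidic aqueous second stage releases the free boronic acid needed for base-free transmetalation to rhodium, the stereocentre not being involved.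

**Step 5**
Reactants: 9 [(4S)-4-(3,5-dimethoxyphenyl)-7-methoxy-2-oxochroman-5-yl]boronic acid; 10 6-chlorocoumarin
Product: 11 (4S)-6-chloro-4-[(4S)-4-(3,5-dimethoxyphenyl)-7-methoxy-2-oxochroman-5-yl]chroman-2-one
Conditions: 10 (3 equiv), Rh(acac)(C2H4)2 (5 mol%), (S)-Segphos (5.5 mol%), dioxane/H2O 10:1, 60 °C
Reagents that add atoms: none
Why: A second Hayashi–Miyaura 1,4-addition under base-free conditions that keep both aryl lactones closed forms the C3–C4' bond, the (S)-Segphos rhodium aryl choosing under catalyst control the enantioface of 6-chlorocoumarin that sets the new C4 as S (the later C3), and monovalent rhodium does not touch the aryl chloride.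

**Step 6**
Reactants: 11 (4S)-6-chloro-4-[(4S)-4-(3,5-dimethoxyphenyl)-7-methoxy-2-oxochroman-5-yl]chroman-2-one
Product: 13 (3R,4S)-3-bromo-4-[(3R,4S)-3-bromo-4-(3,5-dimethoxyphenyl)-7-methoxy-2-oxochroman-5-yl]-6-chlorochroman-2-one, via dilithium bis(enolate) 12 (not isolated)
Conditions: LiN(SiMe3)2 (2.2 equiv), THF, −78 °C; then added by cannula to BrCl2CCCl2Br (2.4 equiv), THF, −78 °C
Reagents that add atoms: 1,2-dibromo-1,1,2,2-tetrachloroethane, BrC(Cl)(Cl)C(Cl)(Cl)Br; lithium bis(trimethylsilyl)amide, [Li+].C[Si](C)(C)[N-][Si](C)(C)C (lithium of 12 only)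
Why: Each lactone enolate takes bromine by halogen transfer on the face anti to the pseudoaxial C4 aryl group (trans, 3R), and this bromine source, unlike Br2 or NBS, does not brominate the electron-rich methoxyarenes, while inverse addition limits proton exchange and double bromination (α-bromination of ester enolates).

**Step 7**
Reactants: 13 (3R,4S)-3-bromo-4-[(3R,4S)-3-bromo-4-(3,5-dimethoxyphenyl)-7-methoxy-2-oxochroman-5-yl]-6-chlorochroman-2-one
Product: 14 (2S,3S)-4-[(2S,3S)-2-carboxy-5-chloro-2,3-dihydro-1-benzofuran-3-yl]-3-(3,5-dimethoxyphenyl)-6-methoxy-2,3-dihydro-1-benzofuran-2-carboxylic acid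
Conditions: NaOH (6 equiv), THF/H2O, 0 °C to rt; then 1 M HCl to pH 2
Reagents that add atoms: sodium hydroxide, [Na+].[OH-]
Why: Hydroxide opens each aryl lactone to a phenoxide and an α-bromo carboxylate, and 5-exo-tet SN2 displacement of bromide with inversion closes rings D1 and D2 (ring contraction of 3-halodihydrocoumarins to dihydrobenzofuran-2-carboxylic acids), giving the trans acids, whose C2 and C2' configuration is in any case erased in step 8.

**Step 8**
Reactants: 14 (2S,3S)-4-[(2S,3S)-2-carboxy-5-chloro-2,3-dihydro-1-benzofuran-3-yl]-3-(3,5-dimethoxyphenyl)-6-methoxy-2,3-dihydro-1-benzofuran-2-carboxylic acid; 15 4-bromoanisole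
Product: 16 (2S,3S)-5-chloro-3-[(2S,3S)-3-(3,5-dimethoxyphenyl)-6-methoxy-2-(4-methoxyphenyl)-2,3-dihydro-1-benzofuran-4-yl]-2-(4-methoxyphenyl)-2,3-dihydro-1-benzofuran
Conditions: 15 (5 equiv), Ir[dF(CF3)ppy]2(dtbbpy)PF6 (2 mol%), NiCl2(dme) (20 mol%), 4,4'-di-tert-butyl-2,2'-bipyridine (20 mol%), Cs2CO3 (3 equiv), degassed DMF, blue LEDs (450 nm), 25 °C
Reagents that add atoms: none
Why: Photoexcited trivalent iridium oxidises each caesium carboxylate of 14, loss of CO2 gives the α-oxy radical at C2 or C2', the radical is captured by the divalent nickel aryl formed from zerovalent nickel and the C–Br bond of 15, and reductive elimination from trivalent nickel forms the C2–aryl and C2'–aryl bonds while the reduced iridium returns nickel to the zerovalent state. The closest known reaction type is the iridium-photoredox and nickel dual-catalytic decarboxylative arylation of cyclic α-oxy and α-amino acids with aryl bromides, here run twice in one molecule with an electron-rich bromide in excess. The step closes no ring, since both dihydrobenzofuran rings are already in place. C2 and C2' are formed from planar radicals, so the acid configuration does not matter, and each is set by the aryl group on the neighbouring C3 or C3', which blocks one face so that nickel binds and delivers the anisyl group anti to it (trans rings, 2S and 2'S). The step needs C–Br over C–Cl selectivity, which the weaker C–Br bond and the electron-rich chloroarene of ring D1 (chlorine para to O1) should secure at room temperature. It also needs radical capture to outrun a 1,2-aryl shift from C3 to C2, which the strain of a spiro-bicyclic transition state inside the five-membered ring should disfavour.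

**Step 9**
Reactants: 16 (2S,3S)-5-chloro-3-[(2S,3S)-3-(3,5-dimethoxyphenyl)-6-methoxy-2-(4-methoxyphenyl)-2,3-dihydro-1-benzofuran-4-yl]-2-(4-methoxyphenyl)-2,3-dihydro-1-benzofuran; 17 3,5-dimethoxystyrene
Product: 18 (2S,3S)-5-[(E)-2-(3,5-dimethoxyphenyl)ethenyl]-3-[(2S,3S)-3-(3,5-dimethoxyphenyl)-6-methoxy-2-(4-methoxyphenyl)-2,3-dihydro-1-benzofuran-4-yl]-2-(4-methoxyphenyl)-2,3-dihydro-1-benzofuran
Conditions: 17 (1.5 equiv), Pd2(dba)3 (2.5 mol%), P(t-Bu)3 (10 mol%), Cy2NMe (1.5 equiv), dioxane, 110 °C
Reagents that add atoms: none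
Why: Heck reaction of the aryl chloride, in which the bulky electron-rich phosphine allows oxidative addition of zerovalent palladium into the C–Cl bond and syn insertion of the styrene followed by syn β-hydride elimination gives the (E)-stilbene, with none of the four stereocentres involved.

**Step 10**
Reactants: 18 (2S,3S)-5-[(E)-2-(3,5-dimethoxyphenyl)ethenyl]-3-[(2S,3S)-3-(3,5-dimethoxyphenyl)-6-methoxy-2-(4-methoxyphenyl)-2,3-dihydro-1-benzofuran-4-yl]-2-(4-methoxyphenyl)-2,3-dihydro-1-benzofuran
Product: 19 trans-diptoindonesin B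
Conditions: BBr3 (20 equiv), CH2Cl2, −78 °C to rt; then ice water
Reagents that add atoms: none
Why: BBr3 cleaves all seven aryl methyl ethers by bromide attack at methyl on the boron-complexed ethers, and because the trans-2,3-diaryl dihydrobenzofurans are the thermodynamically preferred isomers, any reversible opening of a benzylic C2–O bond should reclose trans.

**Compound list**

1 | 2-bromo-4,6-dimethoxybenzaldehyde | O=Cc1c(OC)cc(OC)cc1Br | starting material
2 | 2-bromo-6-hydroxy-4-methoxybenzaldehyde | O=Cc1c(O)cc(OC)cc1Br | intermediate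
3 | ethyl (triphenylphosphoranylidene)acetate | CCOC(=O)C=P(c1ccccc1)(c1ccccc1)c1ccccc1 | starting material
4 | ethyl (E)-3-(2-bromo-6-hydroxy-4-methoxyphenyl)acrylate | CCOC(=O)/C=C/c1c(O)cc(OC)cc1Br | intermediate
5 | 5-bromo-7-methoxycoumarin | COc1cc(Br)c2ccc(=O)oc2c1 | intermediate
6 | 3,5-dimethoxyphenylboronic acid | COc1cc(OC)cc(B(O)O)c1 | starting material
7 | (4S)-5-bromo-4-(3,5-dimethoxyphenyl)-7-methoxychroman-2-one | Brc1cc(OC)cc2c1[C@H](c1cc(OC)cc(OC)c1)CC(=O)O2 | intermediate
8 | (4S)-4-(3,5-dimethoxyphenyl)-7-methoxy-5-(4,4,5,5-tetramethyl-1,3,2-dioxaborolan-2-yl)chroman-2-one | CC1(C)OB(OC1(C)C)c1cc(OC)cc2c1[C@H](c1cc(OC)cc(OC)c1)CC(=O)O2 | intermediate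
9 | [(4S)-4-(3,5-dimethoxyphenyl)-7-methoxy-2-oxochroman-5-yl]boronic acid | OB(O)c1cc(OC)cc2c1[C@H](c1cc(OC)cc(OC)c1)CC(=O)O2 | intermediate
10 | 6-chlorocoumarin | O=c1ccc2cc(Cl)ccc2o1 | starting material
11 | (4S)-6-chloro-4-[(4S)-4-(3,5-dimethoxyphenyl)-7-methoxy-2-oxochroman-5-yl]chroman-2-one | O=C1Oc2ccc(Cl)cc2[C@@H](C1)c1cc(OC)cc2c1[C@H](c1cc(OC)cc(OC)c1)CC(=O)O2 | intermediate
12 | dilithium bis(enolate) of 11 (both lactones as C2–C3 lithium enolates; 4S,4'S) | [Li+].[Li+].[O-]C1Oc2ccc(Cl)cc2[C@@H](C=1)c1cc(OC)cc2c1[C@H](c1cc(OC)cc(OC)c1)C=C([O-])O2 | intermediate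
13 | (3R,4S)-3-bromo-4-[(3R,4S)-3-bromo-4-(3,5-dimethoxyphenyl)-7-methoxy-2-oxochroman-5-yl]-6-chlorochroman-2-one (Br trans to the C4 substituent in each lactone) | O=C1Oc2ccc(Cl)cc2[C@@H]([C@H]1Br)c1cc(OC)cc2c1[C@H](c1cc(OC)cc(OC)c1)[C@@H](Br)C(=O)O2 | intermediate
14 | (2S,3S)-4-[(2S,3S)-2-carboxy-5-chloro-2,3-dihydro-1-benzofuran-3-yl]-3-(3,5-dimethoxyphenyl)-6-methoxy-2,3-dihydro-1-benzofuran-2-carboxylic acid (both rings trans) | OC(=O)[C@H]1Oc2ccc(Cl)cc2[C@@H]1c1cc(OC)cc2c1[C@H](c1cc(OC)cc(OC)c1)[C@@H](C(=O)O)O2 | intermediate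
15 | 4-bromoanisole | COc1ccc(Br)cc1 | starting material
16 | (2S,3S)-5-chloro-3-[(2S,3S)-3-(3,5-dimethoxyphenyl)-6-methoxy-2-(4-methoxyphenyl)-2,3-dihydro-1-benzofuran-4-yl]-2-(4-methoxyphenyl)-2,3-dihydro-1-benzofuran | COc1ccc([C@H]2Oc3ccc(Cl)cc3[C@@H]2c2cc(OC)cc3c2[C@H](c2cc(OC)cc(OC)c2)[C@@H](c2ccc(OC)cc2)O3)cc1 | intermediate
17 | 3,5-dimethoxystyrene | C=Cc1cc(OC)cc(OC)c1 | starting material
18 | hepta-O-methyl trans-diptoindonesin B (2S,3S,2'S,3'S; E alkene) | COc1ccc([C@H]2Oc3ccc(/C=C/c4cc(OC)cc(OC)c4)cc3[C@@H]2c2cc(OC)cc3c2[C@H](c2cc(OC)cc(OC)c2)[C@@H](c2ccc(OC)cc2)O3)cc1 | intermediate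
19 | trans-diptoindonesin B (2S,3S,2'S,3'S; E alkene) | Oc1ccc([C@H]2Oc3ccc(/C=C/c4cc(O)cc(O)c4)cc3[C@@H]2c2cc(O)cc3c2[C@H](c2cc(O)cc(O)c2)[C@@H](c2ccc(O)cc2)O3)cc1 | target

**Step count**

Total steps: 10. Longest linear sequence: 10 steps (1 to 19); 3, 6, 10, 15 and 17 enter as purchased reagents.

**Steps most likely to fail**

1. Step 8. Oxidative addition of the electron-rich bromide may be slow, so the α-oxy radicals are reduced and protonated (protodecarboxylation) or dimerise before nickel captures them, and the second coupling may stall after the first. Capture syn to the C3 or C3' aryl group would give cis rings, and slow insertion of nickel into the C–Cl bond or a 1,2-aryl shift of the radical would give constitutional by-products. Fallback, from 14 back to 16: the diacid is esterified with N-hydroxyphthalimide (N,N'-diisopropylcarbodiimide, cat. DMAP, CH2Cl2) to the bis(1,3-dioxoisoindolin-2-yl) diester F1. This redox-active ester is coupled with 4-iodoanisole in a thermal nickel-catalysed reductive cross-electrophile arylation (NiBr2(dme), 4,4'-di-tert-butyl-2,2'-bipyridine, Zn, DMA, rt). The same C2 and C2' radicals arise by reductive fragmentation instead of photo-oxidation, the iodide is engaged far faster than the ring chloride, and the same anti delivery should give 16.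

2. Step 5. Transmetalation and insertion of the ortho-substituted aryl group may be slow, so protodeboronation of 9 outruns addition to the weakly electrophilic coumarin. The resident stereocentre next to the reacting carbon may also oppose the ligand (mismatched pairing) and lower facial selectivity. Fallback, from 7 back to 11, with the roles of the two partners exchanged: a Heck reaction of bromide 7 with methyl acrylate (Pd(OAc)2, P(o-tol)3, Et3N, DMF, 100 °C) gives methyl (E)-3-[(4S)-4-(3,5-dimethoxyphenyl)-7-methoxy-2-oxochroman-5-yl]prop-2-enoate F2. Rh-catalysed asymmetric 1,4-addition of commercial [2-(benzyloxy)-5-chlorophenyl]boronic acid (Rh(acac)(C2H4)2, the BINAP antipode that a model cinnamate shows to give the 3S adduct, dioxane/H2O, 100 °C) gives methyl (3S)-3-[2-(benzyloxy)-5-chlorophenyl]-3-[(4S)-4-(3,5-dimethoxyphenyl)-7-methoxy-2-oxochroman-5-yl]propanoate F3. Debenzylation with BCl3 and pentamethylbenzene at −78 °C (methyl ethers survive) gives methyl (3S)-3-(5-chloro-2-hydroxyphenyl)-3-[(4S)-4-(3,5-dimethoxyphenyl)-7-methoxy-2-oxochroman-5-yl]propanoate F4, which lactonises with TsOH in warm toluene to 11.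

3. Step 10. During the long Lewis-acid exposure needed to cleave seven ethers, the electron-rich stilbene may be protonated or add HBr and oligomerise, and ionisation of a benzylic C2–O bond may be followed by proton loss from C3 instead of reclosure. Fallback, from 16 back to 19, with the demethylation moved ahead of the stilbene: 16 is demethylated with BBr3 (CH2Cl2, −78 to 0 °C) to the 5-chloro pentaphenol F5, which is acetylated (Ac2O, pyridine) to the 5-chloro pentaacetate F6. The Heck reaction of step 9 is then run on F6 with commercial 3,5-diacetoxystyrene (C=Cc1cc(OC(C)=O)cc(OC(C)=O)c1) to give hepta-O-acetyl trans-diptoindonesin B F7. Mild methanolysis (K2CO3, MeOH, argon, 0 °C, then dilute HCl) gives 19 without exposing the stilbene to acid.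

**Further compounds**

F1 | step 8 | bis(1,3-dioxoisoindolin-2-yl) diester of diacid 14 (2S,3S,2'S,3'S) | O=C(ON1C(=O)c2ccccc2C1=O)[C@H]1Oc2ccc(Cl)cc2[C@@H]1c1cc(OC)cc2c1[C@H](c1cc(OC)cc(OC)c1)[C@@H](C(=O)ON1C(=O)c3ccccc3C1=O)O2
F2 | step 5 | methyl (E)-3-[(4S)-4-(3,5-dimethoxyphenyl)-7-methoxy-2-oxochroman-5-yl]prop-2-enoate | COC(=O)/C=C/c1cc(OC)cc2c1[C@H](c1cc(OC)cc(OC)c1)CC(=O)O2
F3 | step 5 | methyl (3S)-3-[2-(benzyloxy)-5-chlorophenyl]-3-[(4S)-4-(3,5-dimethoxyphenyl)-7-methoxy-2-oxochroman-5-yl]propanoate | COC(=O)C[C@H](c1cc(Cl)ccc1OCc1ccccc1)c1cc(OC)cc2c1[C@H](c1cc(OC)cc(OC)c1)CC(=O)O2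
F4 | step 5 | methyl (3S)-3-(5-chloro-2-hydroxyphenyl)-3-[(4S)-4-(3,5-dimethoxyphenyl)-7-methoxy-2-oxochroman-5-yl]propanoate | COC(=O)C[C@H](c1cc(Cl)ccc1O)c1cc(OC)cc2c1[C@H](c1cc(OC)cc(OC)c1)CC(=O)O2
F5 | step 10 | 5-chloro pentaphenol: (2S,3S)-5-chloro-3-[(2S,3S)-3-(3,5-dihydroxyphenyl)-6-hydroxy-2-(4-hydroxyphenyl)-2,3-dihydro-1-benzofuran-4-yl]-2-(4-hydroxyphenyl)-2,3-dihydro-1-benzofuran | Oc1ccc([C@H]2Oc3ccc(Cl)cc3[C@@H]2c2cc(O)cc3c2[C@H](c2cc(O)cc(O)c2)[C@@H](c2ccc(O)cc2)O3)cc1
F6 | step 10 | 5-chloro pentaacetate of F5 | CC(=O)Oc1ccc([C@H]2Oc3ccc(Cl)cc3[C@@H]2c2cc(OC(C)=O)cc3c2[C@H](c2cc(OC(C)=O)cc(OC(C)=O)c2)[C@@H](c2ccc(OC(C)=O)cc2)O3)cc1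
F7 | step 10 | hepta-O-acetyl trans-diptoindonesin B | CC(=O)Oc1ccc([C@H]2Oc3ccc(/C=C/c4cc(OC(C)=O)cc(OC(C)=O)c4)cc3[C@@H]2c2cc(OC(C)=O)cc3c2[C@H](c2cc(OC(C)=O)cc(OC(C)=O)c2)[C@@H](c2ccc(OC(C)=O)cc2)O3)cc1
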